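# Synthesis of Epicalyxin B

**Target check.** Epicalyxin B is a cardamonin-type chalcone. The ring is 2′,4′-dihydroxy-6′-methoxy, with a CH(4-hydroxyphenyl)–CH=CH–CH₂–CH(OH)–CH₂CH₂–C₆H₄OH unit on C3′. C3 is (S), C7 is (R), and both C=C bonds are E.

**Assumptions (one line):** Acetophenone **11** is commercial (otherwise made from 5-methoxyresorcinol by BF₃·OEt₂/AcOH acylation). C3′ is attacked rather than C5′, because C3′ sits between two small OH groups and C5′ is next to OMe. The (+)-Ipc₂B(allyl) reagent gives the (S)-alcohol, and the enantiomer of TRIP that gives 7R is used; both configurations should be confirmed (Mosher analysis, comparison with natural product).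

## Retrosynthesis
1. Epicalyxin B ⇒ its C3-OTBS ether by fluoride removal. The C7–C3′ bond is cut by a catalytic asymmetric 1,6-Friedel–Crafts reaction (new step). The partners are the chalcone C3′–H nucleophile (**12**) and a vinylogous p-quinone methide generated from 1-(4-hydroxyphenyl)allyl alcohol **10**.
2. The E-C5=C6 bond of **10** comes from cross-metathesis of homoallylic silyl ether **5** with 1-(4-silyloxyphenyl)allyl alcohol **8**.
3. The C3 stereocentre comes from Brown asymmetric allylation of 3-(4-silyloxyphenyl)propanal.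
4. The chalcone comes from Claisen–Schmidt condensation of commercial acetophenone **11** with 4-hydroxybenzaldehyde.
5. No ring is constructed; all three arenes are commercial. The C–C bonds form in the order C3–C4 (Brown), C5=C6 (metathesis), C7–C3′ (key step).

## Forward route

**Step 1**
Reactants: **1** methyl 3-(4-hydroxyphenyl)propanoate
Product: **2** methyl 3-(4-TBSO-phenyl)propanoate
Conditions: TBSCl, imidazole, DMF, 0 °C→rt, 3 h
Reagents that add atoms: TBSCl, CC(C)(C)[Si](C)(C)Cl
Why: Silylation of the phenol (standard protection) prevents interference later.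

**Step 2**
Reactants: **2**
Product: **3** 3-(4-TBSO-phenyl)propanal
Conditions: DIBAL-H (1.1 equiv), CH₂Cl₂, −78 °C, 1 h; Rochelle salt work-up
Reagents that add atoms: none (hydride only)
Why: Partial ester reduction stops at the aluminium hemiacetal at −78 °C; the aryl silyl ether survives.

**Step 3**
Reactants: **3**
Product: **4** (S)-1-(4-TBSO-phenyl)hex-5-en-3-ol
Conditions: (+)-Ipc₂B(allyl) from (−)-α-pinene (1.3 equiv), Et₂O, −78 °C, 3 h; then pH 7 buffer, 30% H₂O₂, MeOH, rt
Reagents that add atoms: B-allyldiisopinocampheylborane, C=CCB(C1CC2CC(C1C)C2(C)C)C1CC2CC(C1C)C2(C)C (allyl group retained)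
Why: Brown asymmetric allylboration proceeds through a chair Zimmerman–Traxler transition state, with the reagent delivering allyl to the Re face of the aldehyde and setting C3 as (S). The neutral oxidative work-up spares the aryl TBS ether.

**Step 4**
Reactants: **4**
Product: **5** (S)-bis-TBS ether
Conditions: TBSOTf (1.3 equiv), 2,6-lutidine, CH₂Cl₂, −78→0 °C
Reagents that add atoms: TBSOTf, CC(C)(C)[Si](C)(C)OS(=O)(=O)C(F)(F)F
Why: The secondary alcohol is silylated so that it is inert in the metathesis and Friedel–Crafts steps. The stereocentre is untouched.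

**Step 5**
Reactants: **6** 4-hydroxybenzaldehyde
Product: **7** 4-TBSO-benzaldehyde
Conditions: TBSCl, imidazole, DMF, rt, 2 h
Reagents that add atoms: TBSCl, CC(C)(C)[Si](C)(C)Cl
Why: Standard phenol silylation, so the Grignard reagent is tolerated in the next step.

**Step 6**
Reactants: **7**
Product: **8** racemic 1-(4-TBSO-phenyl)prop-2-en-1-ol
Conditions: CH₂=CHMgBr (1.2 equiv), THF, −78→0 °C
Reagents that add atoms: vinylmagnesium bromide, C=C[Mg]Br
Why: Grignard 1,2-addition to the aldehyde. The carbinol stereocentre is irrelevant because it is destroyed in step 10.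

**Step 7**
Reactants: **5** and **8** (3 equiv)
Product: **9** (E)-allylic alcohol bearing two aryl-OTBS groups and the C3-OTBS (C7 epimers about 1:1)
Conditions: Hoveyda–Grubbs II (5 mol%), CH₂Cl₂ (0.1 M), 40 °C, 16 h
Reagents that add atoms: none (ethylene is lost)
Why: Cross-metathesis of a type I terminal alkene with a type II allylic-alcohol partner gives the E-C5=C6 bond, with excess **8** driving heterocoupling.

**Step 8**
Reactants: **9**
Product: **10** (3S,5E)-3-OTBS-1,7-bis(4-hydroxyphenyl)hept-5-en-7-ol (C7 epimers)
Conditions: LiOAc·2H₂O (0.3 equiv), DMF/H₂O 50:1, rt, 4 h; use crude immediately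
Reagents that add atoms: none
Why: Lithium acetate in wet DMF selectively cleaves aryl silyl ethers and leaves the secondary alkyl TBS ether. This reveals the free p-OH needed to form the quinone methide.

**Step 9**
Reactants: **11** 2′,4′-dihydroxy-6′-methoxyacetophenone and **6** (1.2 equiv)
Product: **12** (E)-1-(2,4-dihydroxy-6-methoxyphenyl)-3-(4-hydroxyphenyl)prop-2-en-1-one
Conditions: KOH (6 equiv), EtOH/H₂O 4:1, rt→50 °C, 24 h; then 1 M HCl to pH 3
Reagents that add atoms: none (water is lost)
Why: Claisen–Schmidt aldol condensation gives the thermodynamic E-enone. Acidification gives the chelated chalcone rather than the flavanone.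

**Step 10 (key step)**
Reactants: **10** (1.0 equiv, limiting) and **12** (2.0 equiv, to suppress bis-alkylation)
Product: **13** 3-O-TBS-epicalyxin B (3S,7R)
Conditions: TRIP (10 mol%, its enantiomer chosen for the 7R product), 4 Å MS, PhMe/CH₂Cl₂ 4:1 (0.04 M), 25 °C, 48 h
Reagents that add atoms: none (water is lost)
Why: Proposed new method: the chiral phosphoric acid dehydrates the 4-hydroxybenzylic allylic alcohol to a δ-alkyl vinylogous p-quinone methide, so both C7 epimers of **10** converge on one acceptor. P–OH then H-bonds the quinone methide carbonyl while P=O binds the 4′-OH of the chalcone. Chalcone C3′ then attacks C7 in a 1,6-fashion, and rearomatisation keeps the E-alkene. The 2′-OH···O=C chelate and the acceptor-type enone do not interfere. The 3,3′-aryl walls of the catalyst fix the face of attack and set C7 as (R), overriding the remote C3 stereocentre. The closest known chemistry is CPA-catalysed 1,6-addition of arenes to p-QMs and Friedel–Crafts allylation. The new features are an alkyl-substituted vinylogous p-QM, an acyl-resorcinol nucleophile bearing free phenols, C3′-selective C–H attack, and 1,6- over 1,8-regiocontrol.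

**Step 11**
Reactants: **13**
Product: **14** epicalyxin B
Conditions: HF·pyridine (large excess), pyridine/THF, 0 °C→rt, 18 h
Reagents that add atoms: none (fluoride is not retained)
Why: Buffered fluoride removes the secondary TBS ether without base-induced chalcone→flavanone cyclisation or alkene isomerisation. C3 and C7 are not epimerisable under these conditions.

## Compound list
1 | methyl 3-(4-hydroxyphenyl)propanoate | COC(=O)CCc1ccc(O)cc1 | starting material
2 | methyl 3-(4-TBSO-phenyl)propanoate | COC(=O)CCc1ccc(O[Si](C)(C)C(C)(C)C)cc1 | intermediate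
3 | 3-(4-TBSO-phenyl)propanal | O=CCCc1ccc(O[Si](C)(C)C(C)(C)C)cc1 | intermediate
4 | (S)-1-(4-TBSO-phenyl)hex-5-en-3-ol | C=CC[C@@H](O)CCc1ccc(O[Si](C)(C)C(C)(C)C)cc1 | intermediate
5 | (S)-bis-TBS ether of 4 | C=CC[C@@H](O[Si](C)(C)C(C)(C)C)CCc1ccc(O[Si](C)(C)C(C)(C)C)cc1 | intermediate
6 | 4-hydroxybenzaldehyde | O=Cc1ccc(O)cc1 | starting material
7 | 4-TBSO-benzaldehyde | O=Cc1ccc(O[Si](C)(C)C(C)(C)C)cc1 | intermediate
8 | 1-(4-TBSO-phenyl)prop-2-en-1-ol (racemic) | C=CC(O)c1ccc(O[Si](C)(C)C(C)(C)C)cc1 | intermediate
9 | (E)-allylic alcohol, two aryl-OTBS and C3-OTBS (C7 epimers) | CC(C)(C)[Si](C)(C)Oc1ccc(cc1)C(O)/C=C/C[C@@H](O[Si](C)(C)C(C)(C)C)CCc1ccc(O[Si](C)(C)C(C)(C)C)cc1 | intermediate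
10 | (3S,5E)-3-OTBS-1,7-bis(4-hydroxyphenyl)hept-5-en-7-ol (C7 epimers) | Oc1ccc(cc1)C(O)/C=C/C[C@@H](O[Si](C)(C)C(C)(C)C)CCc1ccc(O)cc1 | intermediate
11 | 2′,4′-dihydroxy-6′-methoxyacetophenone | COc1cc(O)cc(O)c1C(C)=O | starting material
12 | (E)-2′,4,4′-trihydroxy-6′-methoxychalcone | COc1cc(O)cc(O)c1C(=O)/C=C/c1ccc(O)cc1 | intermediate
13 | 3-O-TBS-epicalyxin B | COc1cc(O)c([C@H](/C=C/C[C@@H](O[Si](C)(C)C(C)(C)C)CCc2ccc(O)cc2)c2ccc(O)cc2)c(O)c1C(=O)/C=C/c1ccc(O)cc1 | intermediate
14 | epicalyxin B | COc1cc(O)c([C@H](/C=C/C[C@@H](O)CCc2ccc(O)cc2)c2ccc(O)cc2)c(O)c1C(=O)/C=C/c1ccc(O)cc1 | target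

## Totals
Total steps: 11. Longest linear sequence: 8 steps (1→2→3→4→7→8→10→11).

## Three steps most likely to fail
1. **Step 10 (proposed new step).** Risks are 1,8- versus 1,6-attack, C3′ versus C5′ selectivity, bis-alkylation, low dr from background reaction, and instability of **10**. Fallback: use a achiral acid (TfOH or Sc(OTf)₃) to make the 1:1 C7 diastereomers of **13** by known Friedel–Crafts allylation, then separate them by preparative HPLC, since C3 is already fixed. Confirm the natural (7R) isomer by comparison with published data.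
2. **Step 7 (cross-metathesis).** Risks are poor heterocoupling and Ru–H isomerisation of the terminal alkene. Fallback: cross-metathesis of **5** with vinyl-Bpin gives the (E)-alkenyl-Bpin. A Rh(I)-catalysed 1,2-addition of this alkenylboron to aldehyde **7** then gives **9**.
3. **Step 9 (Claisen–Schmidt on free phenols).** Risks are low yield and flavanone formation. Fallback: bis-MOM-protect **11**, condense with 4-MOMO-benzaldehyde, remove the MOM groups with HCl/MeOH at 0 °C, and then proceed to step 10.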